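The chain carbons run from C1 at ring A (guaiacyl) to C7 at ring B (syringyl). Everything rests on the C6–C7 disconnection, which uses two built-in polarities. Ring B together with C7 is a para-hydroxybenzyl unit, so the derived para-quinone methide accepts nucleophiles at C7. C6 sits gamma to the C3 carbonyl and is the donor terminus of a dienol silane. A single Lewis acid catalysed 1,6-addition joins the halves, rearomatises ring B and uncovers the (E)-C4=C5 enone. The nucleophilic precursor is the ring A allyl ketone silylated once on its dienol and once on its phenol. Both trimethylsilyl groups leave during work-up, so the coupling ends the synthesis.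

Key step: step 5

Remark on the chemistry: the dienol silane is drawn with the Z geometry at C3=C4 expected from soft enolisation. This geometry disappears in the coupling, so a mixture of isomers would serve equally.

Step 1
Reactants: 1 dihydroferulic acid (3-(4-hydroxy-3-methoxyphenyl)propanoic acid); 2 N,O-dimethylhydroxylamine hydrochloride
Product: 3 Weinreb amide (3-(4-hydroxy-3-methoxyphenyl)-N-methoxy-N-methylpropanamide)
Conditions: EDC·HCl (1.2 equiv), 1-hydroxybenzotriazole (0.2 equiv), Et3N (2.5 equiv), CH2Cl2, 0 °C to rt
Reagents that add atoms: none
Why: Carbodiimide amide coupling (Weinreb amide formation), in which the liberated amine takes the active ester far faster than the weakly nucleophilic guaiacol OH, so the phenol needs no protection.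

Step 2
Reactants: 3 Weinreb amide; 4 allylmagnesium bromide
Product: 5 allyl ketone (1-(4-hydroxy-3-methoxyphenyl)hex-5-en-3-one)
Conditions: 4 (3 equiv, 1 M in Et2O), THF, −78 to −20 °C; cannulated into ice-cold 1 M HCl
Reagents that add atoms: none
Why: Weinreb ketone synthesis, in which the first equivalent of Grignard reagent only deprotonates the phenol, the second forms the chelated tetrahedral adduct that resists over-addition, and the acidic inverse quench releases the beta,gamma-unsaturated ketone without base-induced alkene migration while keeping the expelled amine protonated.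

Step 3
Reactants: 5 allyl ketone
Product: 6 dienol silane (trimethyl{2-methoxy-4-[(3Z)-3-(trimethylsilyloxy)hexa-3,5-dien-1-yl]phenoxy}silane)
Conditions: Me3SiOTf (2.5 equiv), Et3N (4 equiv), CH2Cl2, −78 to 0 °C; evaporation, extraction into dry pentane, filtration under Ar; used crude the same day
Reagents that add atoms: trimethylsilyl trifluoromethanesulfonate, C[Si](C)(C)OS(=O)(=O)C(F)(F)F
Why: Soft enolisation with a silyl triflate and a tertiary amine, in which the C4 hydrogens (alpha to the carbonyl and allylic) are removed far faster than those at C2 to give the conjugated 1-silyloxydiene with the usual Z geometry, the fast low-temperature silylation leaves no time for amine-induced alkene migration, and the same reagent caps the ring A phenol.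

Step 4
Reactants: 7 syringyl alcohol (4-(hydroxymethyl)-2,6-dimethoxyphenol)
Product: 9 syringyl para-quinone methide (2,6-dimethoxy-4-methylidenecyclohexa-2,5-dien-1-one), via 4-(bromomethyl)-2,6-dimethoxyphenol 8 (not isolated)
Conditions: Me3SiBr (1.5 equiv), CH2Cl2, 0 °C, 15 min; brief shake with ice-cold sat. aq NaHCO3; organic layer dried (MgSO4, 0 °C), filtered onto 4 Å MS at −78 °C (about 0.03 M); used within the hour
Reagents that add atoms: bromotrimethylsilane, C[Si](C)(C)Br (its bromine appears in 8 only)
Why: Bromodehydroxylation of an electron-rich benzylic alcohol followed by bicarbonate-induced 1,6-elimination of HBr, the standard entry to lignin-type para-quinone methides, with low temperature, high dilution and the two methoxy groups flanking the carbonyl expected to slow oligomerisation long enough for immediate use.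

Step 5
Reactants: 6 dienol silane; 9 syringyl para-quinone methide
Product: 11 (4E)-7-(4-hydroxy-3,5-dimethoxyphenyl)-1-(4-hydroxy-3-methoxyphenyl)hept-4-en-3-one, via coupled bis(trimethylsilyl) ether 10 (not isolated)
Conditions: Sc(OTf)3 (10 mol %), 4 Å MS, CH2Cl2/EtCN (10:1), −78 °C, cold solution of 9 (1.3 equiv) cannulated into 6 over 1 h; then 1 M HCl, THF, 0 °C
Reagents that add atoms: none
Why: Coordination of Sc(OTf)3 to the carbonyl oxygen of 9 polarises it towards a ring B aryloxide with cationic character at C7; the terminus C6 of 6 attacks C7 through an open transition state, which forms the C6–C7 bond, rearomatises ring B and leaves a C3 silyloxocarbenium ion conjugated with the new C4=C5 alkene, and transfer of that Me3Si group to the aryloxide frees the catalyst and gives 10, whose two aryl silyl ethers are hydrolysed by the dilute acid. The closest known reaction type is the vinylogous Mukaiyama–Michael reaction in its 1,6-variant, the Lewis acid catalysed addition of silyl enol and dienol ethers to para-quinone methides, supported by the gamma-selective alkylation of silyl dienol ethers with stabilised carbocations. No ring is closed and no stereocentre is created, so the C4=C5 geometry is the only stereochemical issue. Gamma over alpha selectivity is required and comes from the substrate, because C6 is a bare CH2 terminus with the larger frontier orbital coefficient, whereas C4 lies next to the silyloxy-bearing C3 and attack there would forgo the conjugation gained in the enone. The E geometry follows from reaction of the s-trans rotamer about C4–C5, favoured because the Z-placed OSiMe3 group clashes with C6 in the s-cis form, and E is also the more stable isomer. Chemoselectivity against self-condensation of 9 and against Friedel–Crafts attack by ring A rests on the slow addition, which keeps 9 scarce next to the far more nucleophilic dienol silane.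

Compound list
1 | dihydroferulic acid, 3-(4-hydroxy-3-methoxyphenyl)propanoic acid | COc1cc(CCC(=O)O)ccc1O | starting material
2 | N,O-dimethylhydroxylamine hydrochloride | CNOC.Cl | starting material
3 | 3-(4-hydroxy-3-methoxyphenyl)-N-methoxy-N-methylpropanamide | COc1cc(CCC(=O)N(C)OC)ccc1O | intermediate
4 | allylmagnesium bromide | C=CC[Mg]Br | starting material
5 | 1-(4-hydroxy-3-methoxyphenyl)hex-5-en-3-one | C=CCC(=O)CCc1ccc(O)c(OC)c1 | intermediate
6 | trimethyl{2-methoxy-4-[(3Z)-3-(trimethylsilyloxy)hexa-3,5-dien-1-yl]phenoxy}silane | C=C/C=C(/CCc1ccc(O[Si](C)(C)C)c(OC)c1)O[Si](C)(C)C | intermediate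
7 | syringyl alcohol, 4-(hydroxymethyl)-2,6-dimethoxyphenol | COc1cc(CO)cc(OC)c1O | starting material
8 | 4-(bromomethyl)-2,6-dimethoxyphenol | COc1cc(CBr)cc(OC)c1O | intermediate
9 | 2,6-dimethoxy-4-methylidenecyclohexa-2,5-dien-1-one | C=C1C=C(OC)C(=O)C(OC)=C1 | intermediate
10 | (4E)-7-[3,5-dimethoxy-4-(trimethylsilyloxy)phenyl]-1-[3-methoxy-4-(trimethylsilyloxy)phenyl]hept-4-en-3-one | COc1cc(CCC(=O)/C=C/CCc2cc(OC)c(O[Si](C)(C)C)c(OC)c2)ccc1O[Si](C)(C)C | intermediate
11 | (4E)-7-(4-hydroxy-3,5-dimethoxyphenyl)-1-(4-hydroxy-3-methoxyphenyl)hept-4-en-3-one | COc1cc(CCC(=O)/C=C/CCc2cc(OC)c(O)c(OC)c2)ccc1O | target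

Total step count: 5. Longest linear sequence: 4 (steps 1, 2, 3 and 5); step 4 is the one-step side branch.

Steps most likely to fail

1. Step 5. Three processes could erode the coupling: bond formation through C4 instead of C6, proton-induced loss of the dienol silyl group, and self-condensation of the methide outrunning the addition. The fallback sets out from 3 and 7 and returns at 11. It builds the enone by olefin cross metathesis at C4=C5 instead of by C6–C7 bond formation.
   - Amide 3 with vinylmagnesium bromide (3 equiv, THF, −78 to 0 °C, inverse quench into cold 1 M HCl) should give 5-(4-hydroxy-3-methoxyphenyl)pent-1-en-3-one F1.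
   - Alcohol 7 with allyltrimethylsilane and Bi(OTf)3 (2 mol %) in CH2Cl2 at 0 °C to rt should give 4-(but-3-en-1-yl)-2,6-dimethoxyphenol F2. This is a dehydrative Hosomi–Sakurai allylation of an electron-rich benzylic alcohol.
   - F1 and F2 with the second-generation Hoveyda–Grubbs catalyst (5 mol %, CH2Cl2, 40 °C) should give 11 directly. Pairing an electron-poor vinyl ketone with a plain terminal alkene favours the cross product and the E isomer, and free phenols are tolerated.

2. Step 4. The methide may oligomerise or rehydrate during the aqueous wash, the drying and the short storage. The fallback sets out from 7 and returns at 10, and it never accumulates free methide.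
   - Alcohol 7 is persilylated (Me3SiCl, Et3N, CH2Cl2) to {[3,5-dimethoxy-4-(trimethylsilyloxy)phenyl]methoxy}trimethylsilane F3, which is distillable and storable.
   - F3 and 6 are combined with Me3SiOTf (10 mol %) in CH2Cl2 at −78 to −20 °C. Catalytic ionisation of the benzylic silyl ether produces the O-silylated methide cation only in trace concentration.
   - Capture of this cation by 6 is a silyl triflate catalysed benzylic alkylation of a silyl enol ether. It should give 10, which then meets the acidic work-up of step 5.

3. Step 3. The C5=C6 alkene may migrate into conjugation before silylation, which would lead to enolisation towards C2. The trimethylsilyl groups may also be lost by hydrolysis while the ammonium salt is removed. The fallback sets out from 5 and returns at 11. It changes the protecting group strategy from traceless to isolable silyl groups at the cost of one step.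
   - Ketone 5 with t-BuMe2SiOTf (2.5 equiv) and Et3N in CH2Cl2 at 0 °C should give tert-butyl{4-[(3Z)-3-(tert-butyldimethylsilyloxy)hexa-3,5-dien-1-yl]-2-methoxyphenoxy}dimethylsilane F4. It survives chromatography on Et3N-deactivated silica, so isomeric dienes and salts can be removed.
   - Coupling of F4 with 9 under the conditions of step 5 with a neutral work-up should give (4E)-7-[4-(tert-butyldimethylsilyloxy)-3,5-dimethoxyphenyl]-1-[4-(tert-butyldimethylsilyloxy)-3-methoxyphenyl]hept-4-en-3-one F5.
   - Bu4NF buffered with AcOH (THF, 0 °C) then gives 11.

Further compounds
F1 | step 5 | 5-(4-hydroxy-3-methoxyphenyl)pent-1-en-3-one | C=CC(=O)CCc1ccc(O)c(OC)c1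
F2 | step 5 | 4-(but-3-en-1-yl)-2,6-dimethoxyphenol | C=CCCc1cc(OC)c(O)c(OC)c1
F3 | step 4 | {[3,5-dimethoxy-4-(trimethylsilyloxy)phenyl]methoxy}trimethylsilane | COc1cc(CO[Si](C)(C)C)cc(OC)c1O[Si](C)(C)C
F4 | step 3 | tert-butyl{4-[(3Z)-3-(tert-butyldimethylsilyloxy)hexa-3,5-dien-1-yl]-2-methoxyphenoxy}dimethylsilane | C=C/C=C(/CCc1ccc(O[Si](C)(C)C(C)(C)C)c(OC)c1)O[Si](C)(C)C(C)(C)C
F5 | step 3 | (4E)-7-[4-(tert-butyldimethylsilyloxy)-3,5-dimethoxyphenyl]-1-[4-(tert-butyldimethylsilyloxy)-3-methoxyphenyl]hept-4-en-3-one | COc1cc(CCC(=O)/C=C/CCc2cc(OC)c(O[Si](C)(C)C(C)(C)C)c(OC)c2)ccc1O[Si](C)(C)C(C)(C)C
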